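The constants used here were drawn at random within sensible limits.

At late times I expected these flasks to stand still, so I asked what would still be working at 40 h and how much one catalyst could have made by then.

    starting material + free catalyst → catalyst intermediate A (k1 = 620 M⁻¹ min⁻¹)
    catalyst intermediate A → catalyst intermediate B (k2 = 1.1 min⁻¹)
    catalyst intermediate B → free catalyst + product (k3 = 7.0 min⁻¹)
    catalyst intermediate A → spent catalyst (k4 = 0.026 min⁻¹)
    starting material + catalyst intermediate B ⇌ idle complex, settled at all times (K5 = 7.9 M⁻¹)

| flask | starting material | free catalyst | time | remark |
|---|---|---|---|---|
| elm | 0.14 M (fed, over 15 h) | 0.060 mM | 40 h | the fed solution adds 0.25 times the starting volume |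
| larch | 0.14 M (fed, over 15 h) | 0.15 mM | 40 h | the fed solution adds 0.25 times the starting volume |
| maple | 0.14 M (fed, over 15 h) | 0.50 mM | 40 h | the fed solution adds 0.25 times the starting volume |
| alder | 0.14 M (fed, over 15 h) | 1.5 mM | 40 h | the fed solution adds 0.25 times the starting volume |

- a species is counted by the starting material in it: one idle complex counts as two
- charges are per starting volume, the dose included; the dosed solution carries all of it
- "hardly changes" means that all values lie within two and a half points (for a concentration: within two and a half percent of the largest)
- run time (elm): 40 h

* amount of product at the end, in percent of the starting material charged for elm, larch, maple, alder, in this order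
* how the row runs (rises, then falls / falls all the way / hardly changes / falls, then rises / rises all the way)

I climbed the time scales from the fastest. Catalyst intermediate B went on to free catalyst and product with a half-life of 0.0990 min, quicker than either exit of catalyst intermediate A. The idle complex holds catalyst intermediate B, past the branch, so I counted it as delay and not as loss.

The next rung was catalyst intermediate A, with a half-life of 0.616 min. Here the catalyst's fate was chosen at every pass, since it could go on to catalyst intermediate B or become spent catalyst, and going on was faster. The number of passes survived on average is the turnover number N, the products one catalyst makes before it is spent:

N = 1.1 min⁻¹ / 0.026 min⁻¹ = 42.3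

The third rung was the working life of a catalyst. Each round took 1.05 min before any wait for starting material, so N rounds took 0.742 h, much less than the dosing time.

The slowest rung was the feed. Alder has the heaviest catalyst charge and so the greatest demand, N times its charge, or 63.5 mM. That is less than the whole charge of starting material, so in my reckoning starting material stayed over. At the feed's pace the demand was delivered in 6.80 h, within the dosing time. I therefore reckoned product as N times the catalyst charge c, over the charge of starting material c_A:

yield = N c / c_A

elm 1.81%, larch 4.53%, maple 15.1%, alder 45.3%

Read in this order, my row ran thus: rises all the way, in proportion to the catalyst charge.

The forecast gave 1.81%, 4.53%, 15.1% and 45.3%, a row that rises all the way, on the ground that “product is about 42 times the catalyst charge and rises in proportion to it”.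

The simulation gave 1.81%, 4.53%, 15.1% and 45.3%, a row that rises all the way. At catalyst intermediate A the way on stood against the way to spent catalyst as 42.3 to one, and in elm spent catalyst was >99.9% of the catalyst at 12.0 h, with 98% of the starting material still there at 40.0 h. In alder the same 42.3 on each catalyst of a charge of 1.5 mM comes to 45.3% of the starting material charged, spent catalyst was >99.9% at 12.0 h, and 54% of the starting material stood unbound at 40.0 h.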